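## The problem

Target 16 is a biflavonoid: a naringenin-type flavanone (rings A, C and B) is joined through C3 to C3'' of an apigenin-type flavone, so the central bond links a stereogenic sp3 carbon to a fully substituted carbon of a second pyranone. There are only two stereocenters, C2 (S) and C3 (R), and they are trans on ring C. C3 lies alpha to the C4 ketone and carries the flavone, so it epimerises easily and settles in the trans, diequatorial arrangement. C2 is therefore the only center that must be set in the absolute sense, and it then controls C3. C2 is itself fragile, because a flavanone can open to a 2'-hydroxychalcone by beta-elimination of O1 under base and reclose without memory. Six phenols have to be carried masked and freed at the end without reducing the flavone C2''=C3'' bond, the C4 ketone or the benzylic C2–O1 bond, and the electron-rich ring A makes any C4 carbinol acid-labile. The feature that opens the chosen approach is that O1 joins the carbinol carbon C2 to the aromatic carbon C8a. Ring C can therefore be closed at the aryl–oxygen bond O1–C8a, which touches no stereocenter, once C2 exists as a secondary alcohol and C8a carries a bromide.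

## Retrosynthesis

**16 to 15 to 14 (six O–benzyl bonds; oxidation level at C4).** The phenols are freed last from hexabenzyl ether 15. Benzyl is preferred to methyl, whose removal needs Lewis acids strong enough to open the flavanone, and to acetal or silyl groups, which would not pass the acidic and basic steps before it. The C4 ketone of 15 is traced back to the secondary alcohol of 14. With a ketone at C4 the open-chain precursor of ring C would be a beta-hydroxy ketone, which fragments or eliminates under the base needed for ring closure. The forward steps must be a neutral oxidation and a hydrogenolysis that stops at the benzyl ethers.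

**14 to 13 (O1–C8a).** This is the key cut. The neighbouring cut O1–C2 (oxa-Michael closure of a chalcone, or displacement at C2) puts the C2 stereocenter itself at stake. Cutting C3–C3'' asks for the union of two finished flavonoids at a hindered, epimerisable carbon with no handle on C2. Cutting O1–C8a leaves the acyclic bromo diol 13, in which C2, C3 and C4 are already in place. The forward reaction must be an aryl etherification that engages the C2 hydroxyl only and breaks no bond to a stereocenter.

**13 to 12 (C2–H).** The C2 carbinol of 13 comes from the aryl ketone of 12 by hydride delivery directed by the C4 hydroxyl, giving the 1,3-anti diol. C4, which ends as a carbonyl, thus serves as a relay that passes its configuration to C2 before it is erased. An undirected reduction would rest on weak 1,2-induction, and a 1,3-syn reduction would lead to the 2,3-cis series. The precursor has one stereocenter less, and the forward step must leave the flavone carbonyl alone.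

**12 to 9 and 4 (C3–C4).** The aldol bond is cut so that ring A arrives as aldehyde 4 and the ring B side as ketone 9. The opposite polarity (ring A as a 2-bromoaryl ketone) would need the enolate of a di-ortho-substituted aryl ketone, whose geometry is not dependable. It would also need an anti aldol, the poorly controlled case for isopinocampheyl ligands, and a Friedel–Crafts acylation in the presence of benzyl ethers. Ketone 9 is an unhindered aryl ketone that should give the Z enolate and hence the syn aldol. The cut halves the molecule. The forward step must control the aldehyde face and avoid retro-aldol cleavage.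

**9 to 7 and 8, 7 to 6 to 5 (C3''–CH2, C3''–I, O–benzyl).** The methylene of 9 is attached to the flavone by ketone alpha-arylation of acetophenone 8 with 3-iodoflavone 7. Iodide 7 comes from tribenzyl ether 6 and 6 from apigenin 5. Building the flavone with the side chain already in place would be longer and would pass through a 1,4-diketone prone to furan formation. The forward steps need C3-selective iodination and a base mild enough for the pyranone.

**4 to 2 to 1 (formyl C–C, O–benzyl).** Aldehyde 4 is the formylation product of dibenzyl ether 2, made from 5-bromoresorcinol 1. The formyl group must enter next to bromine, para to one ether and ortho to the other, which is the normal site for this substitution pattern.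

## Roads not taken

**Alternative 1:** The cut is O1–C2 together with O1''–C2'', both made from the donor–acceptor cyclopropane A1. In the forward step Sc(OTf)3 would break the C2–C3'' bond of A1, a ring A phenol would close ring C at C2, and the 1,3-diketone unit set free would cyclodehydrate to the flavone, giving A2. This road is better than the chosen plan in two respects: two rings form in one operation, and A2 is already at the ketone oxidation level, one hydrogenolysis from 16. Its weak points lie in A1 and in the stereochemistry: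
- A1 carries three aroyl groups and four free ortho-phenols, and its assembly is not short.
- The donor is a 4-alkoxyphenyl group, so the breaking bond ionises to a stabilised benzylic cation. The configuration at C2 is then lost unless the opening is strictly invertive.
- The carbonyl oxygens can trap the cation in a Cloke–Wilson closure to a dihydrofuran, and the phenols of the other ring can compete.

Against the shorter endgame the chosen plan sets a C2–O bond that is made once and never broken again.

**Alternative 2:** The cut removes ring A itself (C8–C8a, C5–C6, C7–C8 and C4a–C5). Blue light would trigger the Wolff rearrangement of diazoketone A3, the ketene function would add siloxyalkyne A4, and four-electron opening followed by six-electron closure would give A5. The merits are real: no aryl halide and no palladium are needed, ring A arrives with the 5-hydroxyl free and the 7-oxygen silylated, and the C4 ketone is present throughout, so the reduction–oxidation detour of the chosen plan disappears. The weak points are in A3: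
- A3 is a dihydropyranone with a doubly activated C3–H and a vinylogous ester that opens by beta-elimination, so C2 is exposed in every basic step, including the diazo transfer.
- The flavone and enone chromophores absorb where the diazoketone does.
- The thermal part of the cascade adds heat to an epimerisable system.
- A3 would take more steps than the eight of the longest sequence below.

The chosen plan pays with two redox steps but uses only established reaction types.

**Alternative 3:** The cut is C3–C4 and O1–C2 in a [4+2] sense. A chiral phosphoric acid would dehydrate hydroxybenzyl alcohol A7 to ortho-quinone methide A8, which would add across the alkene of 3-styrylflavone A6 to give chroman A9. This is the most convergent road and beats the chosen plan on step count: A6 is one coupling away from iodide 7, and ring C with both stereocenters would form in one catalytic step. Its weak points are these: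
- A9 lacks the C4 oxygen. Oxidising that methylene to a ketone in a molecule with twelve other benzylic ether C–H bonds and a doubly activated C2–H has no selective solution, and changing the protecting groups moves the problem to a harsh final deprotection.
- A6 offers the catalyst no hydrogen-bond donor.
- The alkene of A6 is conjugated to an electron-poor pyranone, while A8 prefers electron-rich partners.

The chosen plan carries the C4 oxygen from aldehyde 4 through the whole route, so no C–H oxidation is needed.

Key step: step 8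

Assumption: the Z enol borinate made with Ipc2BOTf is taken to add to one face of an aldehyde, by analogy with syn aldol reactions of ethyl ketones; the reagent is available in both enantiomers from α-pinene, and the route is written for the one that delivers the enolate of 9 to the Si face of 4.

## Route

Step 1
Reactants: 1 5-bromoresorcinol (5-bromobenzene-1,3-diol)
Product: 2 1-bromo-3,5-bis(benzyloxy)benzene
Conditions: BnBr, K2CO3, DMF, 50 °C
Reagents that add atoms: benzyl bromide, BrCc1ccccc1
Why: Williamson ether synthesis; K2CO3 deprotonates both phenols, which displace bromide from benzyl bromide, and the aryl bromide is inert under these conditions.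

Step 2
Reactants: 2 1-bromo-3,5-bis(benzyloxy)benzene
Product: 4 2-bromo-4,6-bis(benzyloxy)benzaldehyde, via aryl iminium chloride 3 (not isolated)
Conditions: POCl3, DMF, 0 to 70 °C; then ice–water
Reagents that add atoms: N,N-dimethylformamide, CN(C)C=O; water, O
Why: Vilsmeier–Haack formylation; the chloroiminium ion attacks the ring carbon para to one benzyloxy group and ortho to the other (next to bromine), the site between the two ethers being more hindered, and iminium salt 3 is hydrolysed on work-up; benzyl ethers tolerate the reagent.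

Step 3
Reactants: 5 apigenin (5,7-dihydroxy-2-(4-hydroxyphenyl)-4H-chromen-4-one)
Product: 6 5,7-bis(benzyloxy)-2-[4-(benzyloxy)phenyl]-4H-chromen-4-one
Conditions: BnBr (excess), K2CO3, DMF, 80 °C
Reagents that add atoms: benzyl bromide, BrCc1ccccc1
Why: Williamson ether synthesis on all three phenols; the 5-hydroxyl is hydrogen-bonded to the C4 carbonyl and reacts last, hence the excess reagent and heat.

Step 4
Reactants: 6 5,7-bis(benzyloxy)-2-[4-(benzyloxy)phenyl]-4H-chromen-4-one
Product: 7 5,7-bis(benzyloxy)-2-[4-(benzyloxy)phenyl]-3-iodo-4H-chromen-4-one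
Conditions: I2, (NH4)2Ce(NO3)6, MeCN, 65 °C
Reagents that add atoms: iodine, II
Why: Oxidative electrophilic iodination; the cerium salt turns I2 into an iodonium equivalent that is taken up by C3, the enol-ether-type carbon of the pyranone, a known outcome for 5,7-dialkoxyflavones; the C3–I bond is the handle for the C3''–C bond of the target.

Step 5
Reactants: 7 5,7-bis(benzyloxy)-2-[4-(benzyloxy)phenyl]-3-iodo-4H-chromen-4-one; 8 1-[4-(benzyloxy)phenyl]ethan-1-one
Product: 9 5,7-bis(benzyloxy)-2-[4-(benzyloxy)phenyl]-3-{2-[4-(benzyloxy)phenyl]-2-oxoethyl}-4H-chromen-4-one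
Conditions: Pd2(dba)3, Xantphos, K3PO4, toluene, 80 °C
Reagents that add atoms: none
Why: Palladium-catalysed ketone alpha-arylation; zerovalent palladium inserts into the C3–I bond of 7, the potassium enolate of 8 displaces iodide on palladium and C–C reductive elimination follows, helped by the wide bite angle of Xantphos; the product is more acidic than 8, rests as its enolate and is too hindered for a second arylation, and the phosphate base spares the pyranone.

Step 6
Reactants: 9 5,7-bis(benzyloxy)-2-[4-(benzyloxy)phenyl]-3-{2-[4-(benzyloxy)phenyl]-2-oxoethyl}-4H-chromen-4-one; 4 2-bromo-4,6-bis(benzyloxy)benzaldehyde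
Product: 12 (2S,3S)-3-[2-bromo-4,6-bis(benzyloxy)phenyl]-1-[4-(benzyloxy)phenyl]-2-{5,7-bis(benzyloxy)-2-[4-(benzyloxy)phenyl]-4-oxo-4H-chromen-3-yl}-3-hydroxypropan-1-one (2,3-syn), via Z boron enolate 10 (not isolated), via boron aldolate 11 (not isolated)
Conditions: Ipc2BOTf (enantiomer selected for the (2S,3S) aldol), iPr2NEt, CH2Cl2, −78 °C; then 4, −78 to −20 °C; then H2O2, pH 7 buffer, MeOH, 0 °C
Reagents that add atoms: none
Why: Diisopinocampheylboron-mediated aldol reaction; the aryl ketone is enolised to Z enolate 10, which adds to the boron-bound aldehyde through a Zimmerman–Traxler chair to give the 2,3-syn aldolate 11, and the isopinocampheyl ligands are expected to direct the enolate to the Si face of 4, which sets C3 of the chain (the future C4) as S and with it C2 of the chain (the future C3) as S; buffered peroxide work-up frees 12 without retro-aldol cleavage.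

Step 7
Reactants: 12 (2S,3S)-3-[2-bromo-4,6-bis(benzyloxy)phenyl]-1-[4-(benzyloxy)phenyl]-2-{5,7-bis(benzyloxy)-2-[4-(benzyloxy)phenyl]-4-oxo-4H-chromen-3-yl}-3-hydroxypropan-1-one
Product: 13 (1S,2R,3S)-1-[2-bromo-4,6-bis(benzyloxy)phenyl]-3-[4-(benzyloxy)phenyl]-2-{5,7-bis(benzyloxy)-2-[4-(benzyloxy)phenyl]-4-oxo-4H-chromen-3-yl}propane-1,3-diol (1,3-anti)
Conditions: Me4NBH(OAc)3, MeCN/AcOH (1:1), −30 °C
Reagents that add atoms: none
Why: Evans–Saksena reduction; the hydroxyl of 12 exchanges an acetate on boron and the bound hydride is delivered intramolecularly to the activated ketone through a chair transition state, giving the 1,3-anti diol, so the new carbinol carbon (the future C2, S) is set by the relay center at the future C4; the flavone carbonyl is a vinylogous ester with no hydroxyl within reach and is not reduced, and the low temperature keeps the ring A benzylic carbinol from ionising.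

Step 8
Reactants: 13 (1S,2R,3S)-1-[2-bromo-4,6-bis(benzyloxy)phenyl]-3-[4-(benzyloxy)phenyl]-2-{5,7-bis(benzyloxy)-2-[4-(benzyloxy)phenyl]-4-oxo-4H-chromen-3-yl}propane-1,3-diol
Product: 14 3-{(2S,3S,4S)-5,7-bis(benzyloxy)-2-[4-(benzyloxy)phenyl]-4-hydroxy-3,4-dihydro-2H-chromen-3-yl}-5,7-bis(benzyloxy)-2-[4-(benzyloxy)phenyl]-4H-chromen-4-one (2,3-trans, 3,4-trans)
Conditions: Pd(OAc)2, 2-(di-tert-butylphosphino)-1,1'-binaphthyl, Cs2CO3, toluene, 70 °C
Reagents that add atoms: none
Why: Pd(OAc)2 is reduced in the flask by the phosphine to zerovalent palladium, which adds oxidatively to the C8a–Br bond of 13; Cs2CO3 then deprotonates the palladium-bound C2 hydroxyl to give an aryl(alkoxo)palladium species in a seven-membered palladacycle, and C–O reductive elimination forms O1–C8a. The closest known reaction type is the intramolecular Buchwald–Hartwig etherification of aryl bromides with secondary alcohols, which gives chromans and 2-arylchromans without loss of configuration at the carbinol carbon. Ring C (O1, C2, C3, C4, C4a, C8a) closes in the 6-exo sense by attack of oxygen on an sp2 carbon, and the (1S,2R,3S) diol maps onto a half-chair with the aryl, flavonyl and hydroxyl groups all equatorial, so the closure carries no conformational penalty. No stereocenter is created: only the O–H and C8a–Br bonds are broken, so C2, C3 and C4 keep their configuration, and the C2–O bond in particular stays intact. The step needs site selectivity between the two hydroxyls: the C4 hydroxyl could only close a four-membered ring, and its five-membered chelate to palladium holds the C4–H bond away from the metal, so it should be at worst a resting state. It also needs reductive elimination to outrun beta-hydride elimination from the C2 alkoxide, which the bulky, electron-rich di-tert-butyl(biaryl)phosphine secures by crowding the metal. Both benzyloxy groups of ring A are meta to C8a and so retard neither oxidative addition nor reductive elimination, and carbonate in toluene leaves the benzyl ethers and the flavone untouched.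

Step 9
Reactants: 14 3-{(2S,3S,4S)-5,7-bis(benzyloxy)-2-[4-(benzyloxy)phenyl]-4-hydroxy-3,4-dihydro-2H-chromen-3-yl}-5,7-bis(benzyloxy)-2-[4-(benzyloxy)phenyl]-4H-chromen-4-one
Product: 15 3-{(2S,3R)-5,7-bis(benzyloxy)-2-[4-(benzyloxy)phenyl]-4-oxo-3,4-dihydro-2H-chromen-3-yl}-5,7-bis(benzyloxy)-2-[4-(benzyloxy)phenyl]-4H-chromen-4-one (2,3-trans)
Conditions: Dess–Martin periodinane, NaHCO3, CH2Cl2, 0 °C to rt
Reagents that add atoms: none
Why: Dess–Martin oxidation of the hindered benzylic C4 alcohol under bicarbonate buffer; C2 is untouched, and C3, now alpha to the ketone, already holds the thermodynamically preferred trans arrangement, so enolisation can only confirm it (the C3 descriptor changes from S to R because C4 gains priority, not because the center moves).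

Step 10
Reactants: 15 3-{(2S,3R)-5,7-bis(benzyloxy)-2-[4-(benzyloxy)phenyl]-4-oxo-3,4-dihydro-2H-chromen-3-yl}-5,7-bis(benzyloxy)-2-[4-(benzyloxy)phenyl]-4H-chromen-4-one
Product: 16 3-[(2S,3R)-5,7-dihydroxy-2-(4-hydroxyphenyl)-4-oxo-3,4-dihydro-2H-chromen-3-yl]-5,7-dihydroxy-2-(4-hydroxyphenyl)-4H-chromen-4-one (CNP0208264.1)
Conditions: H2 (1 atm), Pd/C, THF/MeOH, rt
Reagents that add atoms: none
Why: Hydrogenolysis of the six aryl benzyl ethers; the tetrasubstituted C2''=C3'' bond and the hindered C4 ketone should be reduced far more slowly than aryl benzyl ethers are cleaved, and the neutral medium avoids base-induced opening of the flavanone, so C2 and C3 are retained.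

## Compound list

1 | 5-bromoresorcinol | Oc1cc(O)cc(Br)c1 | starting material
2 | 1-bromo-3,5-bis(benzyloxy)benzene | Brc1cc(OCc2ccccc2)cc(OCc2ccccc2)c1 | intermediate
3 | [2-bromo-4,6-bis(benzyloxy)benzylidene]dimethyliminium chloride (not isolated) | C[N+](C)=Cc1c(Br)cc(OCc2ccccc2)cc1OCc1ccccc1.[Cl-] | intermediate
4 | 2-bromo-4,6-bis(benzyloxy)benzaldehyde | O=Cc1c(Br)cc(OCc2ccccc2)cc1OCc1ccccc1 | intermediate
5 | apigenin | O=c1cc(-c2ccc(O)cc2)oc2cc(O)cc(O)c12 | starting material
6 | 5,7-bis(benzyloxy)-2-[4-(benzyloxy)phenyl]-4H-chromen-4-one | O=c1cc(-c2ccc(OCc3ccccc3)cc2)oc2cc(OCc3ccccc3)cc(OCc3ccccc3)c12 | intermediate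
7 | 5,7-bis(benzyloxy)-2-[4-(benzyloxy)phenyl]-3-iodo-4H-chromen-4-one | O=c1c(I)c(-c2ccc(OCc3ccccc3)cc2)oc2cc(OCc3ccccc3)cc(OCc3ccccc3)c12 | intermediate
8 | 1-[4-(benzyloxy)phenyl]ethan-1-one | CC(=O)c1ccc(OCc2ccccc2)cc1 | starting material
9 | 5,7-bis(benzyloxy)-2-[4-(benzyloxy)phenyl]-3-{2-[4-(benzyloxy)phenyl]-2-oxoethyl}-4H-chromen-4-one | O=C(Cc1c(-c2ccc(OCc3ccccc3)cc2)oc2cc(OCc3ccccc3)cc(OCc3ccccc3)c2c1=O)c1ccc(OCc2ccccc2)cc1 | intermediate
10 | (Z)-enol diisopinocampheylborinate of 9, boron on the former ketone oxygen, oxygen cis to the flavone (not isolated; isopinocampheyl stereochemistry not shown here or in 11) | O=c1c(/C=C(\OB(C2CC3CC(C2C)C3(C)C)C2CC3CC(C2C)C3(C)C)c2ccc(OCc3ccccc3)cc2)c(-c2ccc(OCc3ccccc3)cc2)oc2cc(OCc3ccccc3)cc(OCc3ccccc3)c12 | intermediate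
11 | diisopinocampheylboron aldolate of 12, boron on the carbinol oxygen (not isolated) | CC1C(B(O[C@H](c2c(Br)cc(OCc3ccccc3)cc2OCc2ccccc2)[C@H](c2c(-c3ccc(OCc4ccccc4)cc3)oc3cc(OCc4ccccc4)cc(OCc4ccccc4)c3c2=O)C(=O)c2ccc(OCc3ccccc3)cc2)C2CC3CC(C2C)C3(C)C)CC2CC1C2(C)C | intermediate
12 | (2S,3S)-3-[2-bromo-4,6-bis(benzyloxy)phenyl]-1-[4-(benzyloxy)phenyl]-2-{5,7-bis(benzyloxy)-2-[4-(benzyloxy)phenyl]-4-oxo-4H-chromen-3-yl}-3-hydroxypropan-1-one | O[C@H](c1c(Br)cc(OCc2ccccc2)cc1OCc1ccccc1)[C@H](c1c(-c2ccc(OCc3ccccc3)cc2)oc2cc(OCc3ccccc3)cc(OCc3ccccc3)c2c1=O)C(=O)c1ccc(OCc2ccccc2)cc1 | intermediate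
13 | (1S,2R,3S)-1-[2-bromo-4,6-bis(benzyloxy)phenyl]-3-[4-(benzyloxy)phenyl]-2-{5,7-bis(benzyloxy)-2-[4-(benzyloxy)phenyl]-4-oxo-4H-chromen-3-yl}propane-1,3-diol | O[C@H](c1c(Br)cc(OCc2ccccc2)cc1OCc1ccccc1)[C@H](c1c(-c2ccc(OCc3ccccc3)cc2)oc2cc(OCc3ccccc3)cc(OCc3ccccc3)c2c1=O)[C@H](O)c1ccc(OCc2ccccc2)cc1 | intermediate
14 | 3-{(2S,3S,4S)-5,7-bis(benzyloxy)-2-[4-(benzyloxy)phenyl]-4-hydroxy-3,4-dihydro-2H-chromen-3-yl}-5,7-bis(benzyloxy)-2-[4-(benzyloxy)phenyl]-4H-chromen-4-one | O[C@@H]1c2c(OCc3ccccc3)cc(OCc3ccccc3)cc2O[C@H](c2ccc(OCc3ccccc3)cc2)[C@H]1c1c(-c2ccc(OCc3ccccc3)cc2)oc2cc(OCc3ccccc3)cc(OCc3ccccc3)c2c1=O | intermediate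
15 | 3-{(2S,3R)-5,7-bis(benzyloxy)-2-[4-(benzyloxy)phenyl]-4-oxo-3,4-dihydro-2H-chromen-3-yl}-5,7-bis(benzyloxy)-2-[4-(benzyloxy)phenyl]-4H-chromen-4-one | O=C1c2c(OCc3ccccc3)cc(OCc3ccccc3)cc2O[C@H](c2ccc(OCc3ccccc3)cc2)[C@H]1c1c(-c2ccc(OCc3ccccc3)cc2)oc2cc(OCc3ccccc3)cc(OCc3ccccc3)c2c1=O | intermediate
16 | 3-[(2S,3R)-5,7-dihydroxy-2-(4-hydroxyphenyl)-4-oxo-3,4-dihydro-2H-chromen-3-yl]-5,7-dihydroxy-2-(4-hydroxyphenyl)-4H-chromen-4-one | O=C1c2c(O)cc(O)cc2O[C@H](c2ccc(O)cc2)[C@H]1c1c(-c2ccc(O)cc2)oc2cc(O)cc(O)c2c1=O | target

## Step count and least certain steps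

Total step count: 10. Longest linear sequence: 8 steps (steps 3 to 10, from 5 to 16); the ring A branch (steps 1 and 2) joins at step 6.

**Step 8 (key step).** The most likely failure is diversion of the arylpalladium intermediate before C–O reductive elimination. A free benzylic hydroxyl sits ortho to the metal, and the reacting alkoxide carries a benzylic hydride. The paths are chelation by the C4 hydroxyl followed by hydride transfer and hydrodebromination, or beta-hydride elimination from the C2 alkoxide. The fallback masks the competing hydroxyl while the diol is made. It sets out from 12 and replaces step 7 by an Evans–Tishchenko reduction (SmI2 as catalyst, benzaldehyde, THF, −10 °C). This gives the same 1,3-anti diol with the ring A carbinol oxygen already acylated and the other hydroxyl free, the diol 1-benzoate F1. The palladium closure is then run on F1 with K3PO4 in place of Cs2CO3 to limit acyl migration and gives the flavan-4-yl benzoate F2. Methanolysis (K2CO3, MeOH) returns to 14.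

**Step 6.** The most likely failure is poor facial selectivity on the aldehyde together with slow addition. A bulky enolate carrying a flavone, whose carbonyl can bind boron, meets an electron-rich, 2,6-disubstituted aldehyde, and the adduct is prone to retro-aldol cleavage if the mixture is warmed. The fallback replaces asymmetric induction by resolution. It sets out from 9 and 4 and runs the aldol with achiral Bu2BOTf (iPr2NEt, CH2Cl2, −78 °C), which should give the racemic syn aldol adduct F3. Steps 7 and 8 convert it into the racemic anti diol F4 and the racemic flavan-4-ol F5. F5 is acylated at the C4 hydroxyl with (1S)-camphanic chloride (DMAP, pyridine). The (2S,3R,4S) camphanate F6 is separated from the (2R,3S,4R) camphanate F7 by chromatography or crystallisation, and methanolysis of F6 (K2CO3, MeOH) returns to 14.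

**Step 5.** The most likely failure is loss of iodine by reduction, or conjugate attack of the enolate on the pyranone in place of coupling, since the halide is an alpha-iodo enone and the nucleophile a hard potassium enolate. The fallback builds the side chain by steps that need no enolate. It sets out from 7. Stille coupling with allyltributylstannane (Pd(PPh3)4, toluene, 100 °C) gives the 3-allylflavone F8. Lemieux–Johnson cleavage (OsO4 as catalyst, NaIO4, 2,6-lutidine, dioxane/water) gives the flavon-3-ylacetaldehyde F9. Addition of 4-(benzyloxy)phenylmagnesium bromide (THF, −78 °C) gives the racemic secondary alcohol F10, and Dess–Martin oxidation returns to 9.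

**Step 4.** The most likely failure is iodination of ring A at C6 or C8 in competition with C3, or oxidative damage to the benzyl ethers, because ring A is a doubly alkoxylated arene and the cerium salt is an oxidant. The fallback uses directed metalation in place of electrophilic substitution. It sets out from 6, which is deprotonated at C3 with LiN(iPr)2 in THF at −78 °C. The 3-lithioflavone F11 is quenched with I2 and returns to 7.

**Step 10.** The most likely failure is over-reduction before the hindered 5- and 5''-benzyl ethers are gone: hydrogenolysis of the benzylic C2–O1 bond, or saturation of C2''=C3''. The fallback cleaves the ethers without hydrogen or a metal surface. It sets out from 15, which is treated with BCl3 and pentamethylbenzene as cation scavenger in CH2Cl2 at −78 °C, and returns directly to 16.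

## Further compounds

F1 | step 8 | (1S,2R,3S)-1-[2-bromo-4,6-bis(benzyloxy)phenyl]-3-[4-(benzyloxy)phenyl]-2-{5,7-bis(benzyloxy)-2-[4-(benzyloxy)phenyl]-4-oxo-4H-chromen-3-yl}-3-hydroxypropyl benzoate | O=C(O[C@H](c1c(Br)cc(OCc2ccccc2)cc1OCc1ccccc1)[C@H](c1c(-c2ccc(OCc3ccccc3)cc2)oc2cc(OCc3ccccc3)cc(OCc3ccccc3)c2c1=O)[C@H](O)c1ccc(OCc2ccccc2)cc1)c1ccccc1
F2 | step 8 | (2S,3R,4S)-5,7-bis(benzyloxy)-2-[4-(benzyloxy)phenyl]-3-{5,7-bis(benzyloxy)-2-[4-(benzyloxy)phenyl]-4-oxo-4H-chromen-3-yl}-3,4-dihydro-2H-chromen-4-yl benzoate | O=C(O[C@@H]1c2c(OCc3ccccc3)cc(OCc3ccccc3)cc2O[C@H](c2ccc(OCc3ccccc3)cc2)[C@H]1c1c(-c2ccc(OCc3ccccc3)cc2)oc2cc(OCc3ccccc3)cc(OCc3ccccc3)c2c1=O)c1ccccc1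
F3 | step 6 | racemic syn aldol adduct, (2S,3S)-12 with its (2R,3R) enantiomer | O[C@H](c1c(Br)cc(OCc2ccccc2)cc1OCc1ccccc1)[C@H](c1c(-c2ccc(OCc3ccccc3)cc2)oc2cc(OCc3ccccc3)cc(OCc3ccccc3)c2c1=O)C(=O)c1ccc(OCc2ccccc2)cc1.O[C@@H](c1c(Br)cc(OCc2ccccc2)cc1OCc1ccccc1)[C@@H](c1c(-c2ccc(OCc3ccccc3)cc2)oc2cc(OCc3ccccc3)cc(OCc3ccccc3)c2c1=O)C(=O)c1ccc(OCc2ccccc2)cc1
F4 | step 6 | racemic 1,3-anti diol, (1S,2R,3S)-13 with its (1R,2S,3R) enantiomer | O[C@H](c1c(Br)cc(OCc2ccccc2)cc1OCc1ccccc1)[C@H](c1c(-c2ccc(OCc3ccccc3)cc2)oc2cc(OCc3ccccc3)cc(OCc3ccccc3)c2c1=O)[C@H](O)c1ccc(OCc2ccccc2)cc1.O[C@@H](c1c(Br)cc(OCc2ccccc2)cc1OCc1ccccc1)[C@@H](c1c(-c2ccc(OCc3ccccc3)cc2)oc2cc(OCc3ccccc3)cc(OCc3ccccc3)c2c1=O)[C@@H](O)c1ccc(OCc2ccccc2)cc1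
F5 | step 6 | racemic flavan-4-ol, (2S,3S,4S)-14 with its (2R,3R,4R) enantiomer | O[C@@H]1c2c(OCc3ccccc3)cc(OCc3ccccc3)cc2O[C@H](c2ccc(OCc3ccccc3)cc2)[C@H]1c1c(-c2ccc(OCc3ccccc3)cc2)oc2cc(OCc3ccccc3)cc(OCc3ccccc3)c2c1=O.O[C@H]1c2c(OCc3ccccc3)cc(OCc3ccccc3)cc2O[C@@H](c2ccc(OCc3ccccc3)cc2)[C@@H]1c1c(-c2ccc(OCc3ccccc3)cc2)oc2cc(OCc3ccccc3)cc(OCc3ccccc3)c2c1=O
F6 | step 6 | (2S,3R,4S)-flavan-4-yl (1S,4R)-camphanate of 14 | O=C(O[C@@H]1c2c(OCc3ccccc3)cc(OCc3ccccc3)cc2O[C@H](c2ccc(OCc3ccccc3)cc2)[C@H]1c1c(-c2ccc(OCc3ccccc3)cc2)oc2cc(OCc3ccccc3)cc(OCc3ccccc3)c2c1=O)[C@@]12CC[C@@](C)(C(=O)O1)C2(C)C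
F7 | step 6 | (2R,3S,4R)-flavan-4-yl (1S,4R)-camphanate, diastereomer of F6 | O=C(O[C@H]1c2c(OCc3ccccc3)cc(OCc3ccccc3)cc2O[C@@H](c2ccc(OCc3ccccc3)cc2)[C@@H]1c1c(-c2ccc(OCc3ccccc3)cc2)oc2cc(OCc3ccccc3)cc(OCc3ccccc3)c2c1=O)[C@@]12CC[C@@](C)(C(=O)O1)C2(C)C
F8 | step 5 | 3-allyl-5,7-bis(benzyloxy)-2-[4-(benzyloxy)phenyl]-4H-chromen-4-one | C=CCc1c(-c2ccc(OCc3ccccc3)cc2)oc2cc(OCc3ccccc3)cc(OCc3ccccc3)c2c1=O
F9 | step 5 | {5,7-bis(benzyloxy)-2-[4-(benzyloxy)phenyl]-4-oxo-4H-chromen-3-yl}acetaldehyde | O=CCc1c(-c2ccc(OCc3ccccc3)cc2)oc2cc(OCc3ccccc3)cc(OCc3ccccc3)c2c1=O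
F10 | step 5 | racemic 5,7-bis(benzyloxy)-2-[4-(benzyloxy)phenyl]-3-{2-[4-(benzyloxy)phenyl]-2-hydroxyethyl}-4H-chromen-4-one | OC(Cc1c(-c2ccc(OCc3ccccc3)cc2)oc2cc(OCc3ccccc3)cc(OCc3ccccc3)c2c1=O)c1ccc(OCc2ccccc2)cc1
F11 | step 4 | 5,7-bis(benzyloxy)-2-[4-(benzyloxy)phenyl]-3-lithio-4H-chromen-4-one | [Li]c1c(-c2ccc(OCc3ccccc3)cc2)oc2cc(OCc3ccccc3)cc(OCc3ccccc3)c2c1=O
F0 | step 10 | none | none
A1 | alternative 1 | trans-1-[4-(benzyloxy)benzoyl]-1,3-bis[4-(benzyloxy)-2,6-dihydroxybenzoyl]-2-[4-(benzyloxy)phenyl]cyclopropane | O=C(c1c(O)cc(OCc2ccccc2)cc1O)[C@H]1[C@H](c2ccc(OCc3ccccc3)cc2)C1(C(=O)c1c(O)cc(OCc2ccccc2)cc1O)C(=O)c1ccc(OCc2ccccc2)cc1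
A2 | alternative 1 | (2S,3R) target as its 7,4',7'',4'''-tetrabenzyl ether | O=C1c2c(O)cc(OCc3ccccc3)cc2O[C@H](c2ccc(OCc3ccccc3)cc2)[C@H]1c1c(-c2ccc(OCc3ccccc3)cc2)oc2cc(OCc3ccccc3)cc(O)c2c1=O
A3 | alternative 2 | (2S,3R)-2-[4-(benzyloxy)phenyl]-3-{5,7-bis(benzyloxy)-2-[4-(benzyloxy)phenyl]-4-oxo-4H-chromen-3-yl}-6-(diazoacetyl)-2,3-dihydro-4H-pyran-4-one | O=C1C=C(C(=O)C=[N+]=[N-])O[C@H](c2ccc(OCc3ccccc3)cc2)[C@H]1c1c(-c2ccc(OCc3ccccc3)cc2)oc2cc(OCc3ccccc3)cc(OCc3ccccc3)c2c1=O
A4 | alternative 2 | ethynyl triisopropylsilyl ether | C#CO[Si](C(C)C)(C(C)C)C(C)C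
A5 | alternative 2 | (2S,3R) target as its 7-O-triisopropylsilyl 4',5'',7'',4'''-tetrabenzyl ether | O=C1c2c(O)cc(O[Si](C(C)C)(C(C)C)C(C)C)cc2O[C@H](c2ccc(OCc3ccccc3)cc2)[C@H]1c1c(-c2ccc(OCc3ccccc3)cc2)oc2cc(OCc3ccccc3)cc(OCc3ccccc3)c2c1=O
A6 | alternative 3 | (E)-5,7-bis(benzyloxy)-2-[4-(benzyloxy)phenyl]-3-[4-(benzyloxy)styryl]-4H-chromen-4-one | O=c1c(/C=C/c2ccc(OCc3ccccc3)cc2)c(-c2ccc(OCc3ccccc3)cc2)oc2cc(OCc3ccccc3)cc(OCc3ccccc3)c12
A7 | alternative 3 | 3,5-bis(benzyloxy)-2-(hydroxymethyl)phenol | OCc1c(O)cc(OCc2ccccc2)cc1OCc1ccccc1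
A8 | alternative 3 | 3,5-bis(benzyloxy)-6-methylidenecyclohexa-2,4-dien-1-one (ortho-quinone methide) | C=C1C(=O)C=C(OCc2ccccc2)C=C1OCc1ccccc1
A9 | alternative 3 | (2S,3R)-trans-2-aryl-3-(flavon-3-yl)chroman, the 4-deoxo target as its hexabenzyl ether | C1c2c(OCc3ccccc3)cc(OCc3ccccc3)cc2O[C@H](c2ccc(OCc3ccccc3)cc2)[C@H]1c1c(-c2ccc(OCc3ccccc3)cc2)oc2cc(OCc3ccccc3)cc(OCc3ccccc3)c2c1=O
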